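**Plan**

- Retrosynthesis: ring D is opened at the C6 acyl–O bond and the butanoate is removed; ring B is cut at C1–C7a and C2–C3 (acrolein [4+2]); ring C at C4a=C7a (enyne metathesis, which also delivers C3) and at C6–C7 (syn aldol with acrolein); the chain at C4a–C5 and C4≡C4a; ring A at C1'–C2' and C5'–C6'.
- Enabling feature: C1' of ring A is quaternary and carries a methyl group, the ring CH2 C6' and C4. This is the substitution pattern of the α-carbon of methacrolein, so methacrolein supplies C4, C1', the methyl group and C6', and a 1-amino-3-siloxybutadiene supplies C2'–C5'.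
- Forward order: ring A first (step 1); gem-dimethylation at C5' and deoxygenation of C4'; formyl → alkyne → pentynoic acid; aldol; ring C; ring B; butanoate; ring D last.
- Stereochemistry: C1' from the chiral diol catalyst; C6 and C7 from the oxazolidinone-controlled syn aldol; C7a from addition of acrolein anti to the C7 silyloxy group; C1 by equilibration to the equatorial aldehyde.

Key step: step 1

Locants: ring A (trimethylcyclohexane) C1'–C6', with C1' quaternary and C5' the gem-dimethyl carbon; ring B (cyclohexene) C1 (CH2O-bearing), C2, C3, C4 (bears ring A), C4a, C7a; ring C (cyclopentane) C4a, C5, C6 (carboxyl), C7 (oxygen), C7a; ring D the β-lactone.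

The enantiomer of the diol that delivers the (R)-aldehyde 4 is used in step 1.

**Step 1**
Reactants: 1 methacrolein; 2 (E)-1-(dimethylamino)-3-(tert-butyldimethylsilyloxy)buta-1,3-diene
Product: 4 (R)-1-methyl-4-oxocyclohex-2-ene-1-carbaldehyde, via endo cycloadduct 3 (not isolated)
Conditions: 1-naphthyl-TADDOL (20 mol%; enantiomer chosen for (R)-4), toluene, −80 °C; then AcCl, CH2Cl2/Et2O, −78 °C
Reagents that add atoms: methacrolein, C=C(C)C=O; (E)-1-(dimethylamino)-3-(tert-butyldimethylsilyloxy)buta-1,3-diene, CN(C)/C=C/C(=C)O[Si](C)(C)C(C)(C)C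
Why: The diol hydrogen-bonds to the formyl oxygen of 1, lowering its LUMO and blocking one enantioface, and diene 2 adds in a concerted, asynchronous, endo-selective [4+2] cycloaddition, the known hydrogen-bond-catalysed Diels–Alder reaction of α-substituted acroleins with 1-amino-3-siloxy dienes. Ring A closes as a six-membered carbocycle in the suprafacial [4π+2π] mode, the CH2 terminus of the diene bonding to the β-carbon of 1 (C5'–C6') and the amino-bearing terminus to the α-carbon (C1'–C2'). The only stereocentre that survives, quaternary C1', is set by the chiral diol, and the amine-bearing centre of 3 is erased on work-up. Acetyl chloride acylates the allylic amine of 3, the silyl enol ether expels dimethylacetamide and chloride removes the silyl group, giving enone 4 with the aldehyde intact. Regiocontrol follows from the push–pull polarisation of 2 (largest HOMO coefficient at its CH2 terminus) against the β-carbon of the enal. Enantiofacial control is the one selectivity that must be supplied, and the catalyst supplies it.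

**Step 2**
Reactants: 4 enone aldehyde; 5 1,2-bis(trimethylsilyloxy)ethane
Product: 6 (R)-4-(1,3-dioxolan-2-yl)-4-methylcyclohex-2-en-1-one
Conditions: TMSOTf (2 mol%), CH2Cl2, −78 °C; pyridine quench
Reagents that add atoms: 1,2-bis(trimethylsilyloxy)ethane, C[Si](C)(C)OCCO[Si](C)(C)C
Why: Silyl-triflate-catalysed acetalisation with the bis-silyl ether of glycol is selective for aldehydes over conjugated ketones at low temperature, so only the formyl group is masked.

**Step 3**
Reactants: 6 dioxolane enone; 7 iodomethane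
Product: 9 (R)-4-(1,3-dioxolan-2-yl)-4,6,6-trimethylcyclohex-2-en-1-one, via monomethyl enone 8 (not isolated)
Conditions: KOtBu (2.5 equiv), MeI (5 equiv), THF, 0 °C → rt
Reagents that add atoms: iodomethane, CI
Why: Because C4 is quaternary the enone can enolise only at C6 (C5' of the target), so the cross-conjugated enolate is C-methylated twice there (exhaustive enolate alkylation).

**Step 4**
Reactants: 9 trimethyl enone
Product: 10 (S)-4-(1,3-dioxolan-2-yl)-2,2,4-trimethylcyclohexan-1-one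
Conditions: H2 (1 atm), 10% Pd/C, EtOAc, rt
Reagents that add atoms: none
Why: Heterogeneous hydrogenation saturates the disubstituted enone C=C and leaves ketone and acetal alone, and C1' stays stereogenic because the gem-dimethyl group already differentiates the two ring arms.

**Step 5**
Reactants: 10 saturated ketone
Product: 12 2-[(1S)-1,3,3-trimethylcyclohexyl]-1,3-dioxolane, via hydrazone 11 (not isolated)
Conditions: N2H4·H2O, KOH, diethylene glycol, 130 °C then 200 °C
Reagents that add atoms: none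
Why: Wolff–Kishner reduction (Huang-Minlon procedure) removes the ketone through its hydrazone under base, which the dioxolane tolerates, as is routine for 2,2-dimethylcyclohexanones.

**Step 6**
Reactants: 12 deoxygenated dioxolane; 13 water
Product: 14 (1S)-1,3,3-trimethylcyclohexane-1-carbaldehyde
Conditions: 1 M HCl, THF, 45 °C
Reagents that add atoms: water, O
Why: Acid-catalysed acetal hydrolysis frees the aldehyde, which is non-enolisable and therefore configurationally safe.

**Step 7**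
Reactants: 14 ring A aldehyde; 15 dimethyl (1-diazo-2-oxopropyl)phosphonate
Product: 16 (1S)-1-ethynyl-1,3,3-trimethylcyclohexane
Conditions: K2CO3, MeOH, 0 °C → rt
Reagents that add atoms: dimethyl (1-diazo-2-oxopropyl)phosphonate, COP(=O)(OC)C(=[N+]=[N-])C(C)=O
Why: Seyferth–Gilbert homologation in the Ohira–Bestmann variant, which works well on non-enolisable α-quaternary aldehydes (olefination, loss of N2, 1,2-shift in the alkylidene carbene).

**Step 8**
Reactants: 16 ring A alkyne; 17 oxetane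
Product: 19 5-[(1S)-1,3,3-trimethylcyclohexyl]pent-4-yn-1-ol, via lithium acetylide 18 (not isolated)
Conditions: n-BuLi, THF, −78 °C; then BF3·OEt2, oxetane, −78 °C; aq. NH4Cl
Reagents that add atoms: oxetane, C1COC1
Why: BF3-promoted opening of oxetane by a lithium acetylide is an established way to add the three-carbon alcohol chain in one operation.

**Step 9**
Reactants: 19 alkynol; 13 water
Product: 21 5-[(1S)-1,3,3-trimethylcyclohexyl]pent-4-ynoic acid, via alkynal 20 (not isolated)
Conditions: TEMPO (20 mol%), PhI(OAc)2 (2.2 equiv), MeCN/H2O (1:1), rt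
Reagents that add atoms: water, O
Why: Oxoammonium-mediated oxidation takes the primary alcohol through the aldehyde and its hydrate to the acid without touching the alkyne.

**Step 10**
Reactants: 21 alkynoic acid; 22 (R)-4-benzyl-1,3-oxazolidin-2-one
Product: 24 (R)-4-benzyl-3-{5-[(1S)-1,3,3-trimethylcyclohexyl]pent-4-ynoyl}-1,3-oxazolidin-2-one, via mixed pivalic anhydride 23 (not isolated)
Conditions: PivCl, Et3N, THF, −20 °C; then LiCl, 22, −20 °C → rt
Reagents that add atoms: (R)-4-benzyl-1,3-oxazolidin-2-one, O=C1N[C@H](Cc2ccccc2)CO1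
Why: N-Acylation of the oxazolidinone by a mixed pivalic anhydride with LiCl/Et3N is the standard attachment of this auxiliary.

**Step 11**
Reactants: 24 acyl oxazolidinone; 25 acrolein
Product: 28 (R)-4-benzyl-3-[(2R,3S)-3-hydroxy-2-{3-[(1S)-1,3,3-trimethylcyclohexyl]prop-2-yn-1-yl}pent-4-enoyl]-1,3-oxazolidin-2-one, via boron enolate 26 (not isolated), via boron aldolate 27 (not isolated)
Conditions: Bu2BOTf, i-Pr2NEt, CH2Cl2, −78 → 0 °C; acrolein, −78 → 0 °C; then pH 7 buffer, MeOH, 30% H2O2, 0 °C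
Reagents that add atoms: acrolein, C=CC=O
Why: Evans syn aldol, in which the (Z)-boron enolate reacts through a Zimmerman–Traxler chair with one enolate face shielded by the benzyl group of the (R)-auxiliary, setting C6 (R) and C7 (S) with the syn relationship the cis lactone requires.

**Step 12**
Reactants: 28 aldol adduct; 29 2-(trimethylsilyl)ethanol
Product: 30 2-(trimethylsilyl)ethyl (2R,3S)-3-hydroxy-2-{3-[(1S)-1,3,3-trimethylcyclohexyl]prop-2-yn-1-yl}pent-4-enoate
Conditions: 29 (3 equiv), n-BuLi (2 equiv), THF, −20 → 0 °C; aq. NH4Cl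
Reagents that add atoms: 2-(trimethylsilyl)ethanol, OCC[Si](C)(C)C
Why: A lithium alkoxide displaces the oxazolidinone at the exocyclic carbonyl (transesterification, as with lithium benzyloxide), installing an ester that fluoride removes later, and the low temperature holds back retro-aldol.

**Step 13**
Reactants: 30 hydroxy ester; 31 tert-butyldimethylsilyl triflate
Product: 32 2-(trimethylsilyl)ethyl (2R,3S)-3-[(tert-butyldimethylsilyl)oxy]-2-{3-[(1S)-1,3,3-trimethylcyclohexyl]prop-2-yn-1-yl}pent-4-enoate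
Conditions: TBSOTf, 2,6-lutidine, CH2Cl2, −78 → 0 °C
Reagents that add atoms: tert-butyldimethylsilyl triflate, CC(C)(C)[Si](C)(C)OS(=O)(=O)C(F)(F)F
Why: Silyl triflate with a hindered base silylates the secondary allylic alcohol, and the bulky ether later shields one face of ring C.

**Step 14**
Reactants: 32 silyl ether enyne
Product: 33 2-(trimethylsilyl)ethyl (1R,2S)-2-[(tert-butyldimethylsilyl)oxy]-4-{1-[(1S)-1,3,3-trimethylcyclohexyl]ethenyl}cyclopent-3-ene-1-carboxylate
Conditions: second-generation Grubbs catalyst RuCl2(=CHPh)(H2IMes)(PCy3) (10 mol%), ethylene (1 atm), toluene, 80 °C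
Reagents that add atoms: none
Why: Ring-closing enyne metathesis in the exo mode closes five-membered ring C (C4a=C7a) and transfers the alkene CH2 to C4 to give the 1,3-diene; ethylene keeps the ruthenium methylidene turning over, and 1,6-enynes with silyl-substituted and other hindered internal alkynes are known to cyclise with this catalyst.

**Step 15**
Reactants: 33 diene; 25 acrolein
Product: 34 2-(trimethylsilyl)ethyl (1S,2R,7R,7aR)-1-[(tert-butyldimethylsilyl)oxy]-7-formyl-4-[(1S)-1,3,3-trimethylcyclohexyl]-2,3,5,6,7,7a-hexahydro-1H-indene-2-carboxylate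
Conditions: acrolein (3 equiv), Me2AlCl (0.3 equiv), CH2Cl2, −78 → −40 °C
Reagents that add atoms: acrolein, C=CC=O
Why: In this Lewis-acid-catalysed Diels–Alder reaction the formyl-bearing carbon bonds to C7a (ortho to the ring C terminus, para to the ring A-bearing C4) and acrolein approaches the face of ring C opposite to the C7 silyloxy and C6 ester groups, which fixes C7a; endo addition gives mainly C1 epimer 34, and both C1 epimers converge in step 16.

**Step 16**
Reactants: 34 Diels–Alder aldehyde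
Product: 36 2-(trimethylsilyl)ethyl (1S,2R,7S,7aR)-1-[(tert-butyldimethylsilyl)oxy]-7-(hydroxymethyl)-4-[(1S)-1,3,3-trimethylcyclohexyl]-2,3,5,6,7,7a-hexahydro-1H-indene-2-carboxylate, via equatorial aldehyde 35 (not isolated)
Conditions: DBU (0.3 equiv), CH2Cl2, rt; then MeOH, NaBH4, −20 → 0 °C
Reagents that add atoms: none
Why: Base-mediated epimerisation through the enol should favour the equatorial aldehyde, trans to C7 (C1–H anti to C7a–H), and NaBH4 then reduces the aldehyde chemoselectively beside the hindered ester; the minor C1 epimer is removed at the alcohol stage.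

**Step 17**
Reactants: 36 primary alcohol; 37 butanoic anhydride
Product: 38 2-(trimethylsilyl)ethyl (1S,2R,7S,7aR)-7-[(butanoyloxy)methyl]-1-[(tert-butyldimethylsilyl)oxy]-4-[(1S)-1,3,3-trimethylcyclohexyl]-2,3,5,6,7,7a-hexahydro-1H-indene-2-carboxylate
Conditions: (PrCO)2O, pyridine, DMAP (cat.), CH2Cl2, 0 °C → rt
Reagents that add atoms: butanoic anhydride, CCCC(=O)OC(=O)CCC
Why: DMAP-catalysed acylation of the only free hydroxyl, a primary alcohol.

**Step 18**
Reactants: 38 butanoate
Product: 40 (1S,2R,7S,7aR)-7-[(butanoyloxy)methyl]-1-hydroxy-4-[(1S)-1,3,3-trimethylcyclohexyl]-2,3,5,6,7,7a-hexahydro-1H-indene-2-carboxylic acid, via silyl ether acid 39 (not isolated)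
Conditions: Bu4NF (4 equiv), THF, 0 °C → rt; aq. NH4Cl
Reagents that add atoms: none
Why: Fluoride cleaves the 2-(trimethylsilyl)ethyl ester by β-elimination and then the silyl ether, both orthogonal to the butanoate.

**Step 19**
Reactants: 40 hydroxy acid
Product: 42 target, via mixed sulfonic anhydride 41 (not isolated)
Conditions: PhSO2Cl (2 equiv), pyridine, 0 → 5 °C
Reagents that add atoms: none
Why: β-Lactonisation by carboxyl activation, in which the cis C7 hydroxyl attacks the mixed anhydride, so the C7–O bond is untouched and the cis fusion of ring D is retained.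

**Compound list**

1 | methacrolein | C=C(C)C=O | starting material
2 | (E)-1-(dimethylamino)-3-(tert-butyldimethylsilyloxy)buta-1,3-diene | CN(C)/C=C/C(=C)O[Si](C)(C)C(C)(C)C | starting material
3 | (1R,2S)-2-(dimethylamino)-1-methyl-4-[(tert-butyldimethylsilyl)oxy]cyclohex-3-ene-1-carbaldehyde (endo cycloadduct, formed in the flask) | O=C[C@@]1(C)[C@@H](N(C)C)C=C(O[Si](C)(C)C(C)(C)C)CC1 | intermediate
4 | (R)-1-methyl-4-oxocyclohex-2-ene-1-carbaldehyde | O=C[C@@]1(C)C=CC(=O)CC1 | intermediate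
5 | 1,2-bis(trimethylsilyloxy)ethane | C[Si](C)(C)OCCO[Si](C)(C)C | starting material
6 | (R)-4-(1,3-dioxolan-2-yl)-4-methylcyclohex-2-en-1-one | O1CCOC1[C@@]2(C)C=CC(=O)CC2 | intermediate
7 | iodomethane | CI | starting material
8 | (4R)-4-(1,3-dioxolan-2-yl)-4,6-dimethylcyclohex-2-en-1-one (C6 epimers, formed in the flask) | O1CCOC1[C@@]2(C)C=CC(=O)C(C)C2 | intermediate
9 | (R)-4-(1,3-dioxolan-2-yl)-4,6,6-trimethylcyclohex-2-en-1-one | O1CCOC1[C@@]2(C)C=CC(=O)C(C)(C)C2 | intermediate
10 | (S)-4-(1,3-dioxolan-2-yl)-2,2,4-trimethylcyclohexan-1-one | O1CCOC1[C@@]2(C)CCC(=O)C(C)(C)C2 | intermediate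
11 | hydrazone of 10 (formed in the flask) | O1CCOC1[C@@]2(C)CCC(=NN)C(C)(C)C2 | intermediate
12 | 2-[(1S)-1,3,3-trimethylcyclohexyl]-1,3-dioxolane | O1CCOC1[C@@]2(C)CCCC(C)(C)C2 | intermediate
13 | water | O | starting material
14 | (1S)-1,3,3-trimethylcyclohexane-1-carbaldehyde | O=C[C@@]1(C)CCCC(C)(C)C1 | intermediate
15 | dimethyl (1-diazo-2-oxopropyl)phosphonate | COP(=O)(OC)C(=[N+]=[N-])C(C)=O | starting material
16 | (1S)-1-ethynyl-1,3,3-trimethylcyclohexane | C#C[C@@]1(C)CCCC(C)(C)C1 | intermediate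
17 | oxetane | C1COC1 | starting material
18 | lithium acetylide of 16 (formed in the flask) | [Li]C#C[C@@]1(C)CCCC(C)(C)C1 | intermediate
19 | 5-[(1S)-1,3,3-trimethylcyclohexyl]pent-4-yn-1-ol | OCCCC#C[C@@]1(C)CCCC(C)(C)C1 | intermediate
20 | 5-[(1S)-1,3,3-trimethylcyclohexyl]pent-4-ynal (formed in the flask) | O=CCCC#C[C@@]1(C)CCCC(C)(C)C1 | intermediate
21 | 5-[(1S)-1,3,3-trimethylcyclohexyl]pent-4-ynoic acid | OC(=O)CCC#C[C@@]1(C)CCCC(C)(C)C1 | intermediate
22 | (R)-4-benzyl-1,3-oxazolidin-2-one | O=C1N[C@H](Cc2ccccc2)CO1 | starting material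
23 | mixed anhydride of 21 and pivalic acid (formed in the flask) | CC(C)(C)C(=O)OC(=O)CCC#C[C@@]1(C)CCCC(C)(C)C1 | intermediate
24 | (R)-4-benzyl-3-{5-[(1S)-1,3,3-trimethylcyclohexyl]pent-4-ynoyl}-1,3-oxazolidin-2-one | O=C(CCC#C[C@@]1(C)CCCC(C)(C)C1)N2[C@H](Cc3ccccc3)COC2=O | intermediate
25 | acrolein | C=CC=O | starting material
26 | (Z)-dibutylboron enolate of 24 (formed in the flask) | CCCCB(CCCC)O/C(=C\CC#C[C@@]1(C)CCCC(C)(C)C1)N2[C@H](Cc3ccccc3)COC2=O | intermediate
27 | dibutylboron aldolate of 28 (formed in the flask) | C=C[C@H](OB(CCCC)CCCC)[C@@H](CC#C[C@@]1(C)CCCC(C)(C)C1)C(=O)N2[C@H](Cc3ccccc3)COC2=O | intermediate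
28 | (R)-4-benzyl-3-[(2R,3S)-3-hydroxy-2-{3-[(1S)-1,3,3-trimethylcyclohexyl]prop-2-yn-1-yl}pent-4-enoyl]-1,3-oxazolidin-2-one | C=C[C@H](O)[C@@H](CC#C[C@@]1(C)CCCC(C)(C)C1)C(=O)N2[C@H](Cc3ccccc3)COC2=O | intermediate
29 | 2-(trimethylsilyl)ethanol | OCC[Si](C)(C)C | starting material
30 | 2-(trimethylsilyl)ethyl (2R,3S)-3-hydroxy-2-{3-[(1S)-1,3,3-trimethylcyclohexyl]prop-2-yn-1-yl}pent-4-enoate | C=C[C@H](O)[C@@H](CC#C[C@@]1(C)CCCC(C)(C)C1)C(=O)OCC[Si](C)(C)C | intermediate
31 | tert-butyldimethylsilyl triflate | CC(C)(C)[Si](C)(C)OS(=O)(=O)C(F)(F)F | starting material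
32 | 2-(trimethylsilyl)ethyl (2R,3S)-3-[(tert-butyldimethylsilyl)oxy]-2-{3-[(1S)-1,3,3-trimethylcyclohexyl]prop-2-yn-1-yl}pent-4-enoate | C=C[C@H](O[Si](C)(C)C(C)(C)C)[C@@H](CC#C[C@@]1(C)CCCC(C)(C)C1)C(=O)OCC[Si](C)(C)C | intermediate
33 | 2-(trimethylsilyl)ethyl (1R,2S)-2-[(tert-butyldimethylsilyl)oxy]-4-{1-[(1S)-1,3,3-trimethylcyclohexyl]ethenyl}cyclopent-3-ene-1-carboxylate | C=C([C@@]1(C)CCCC(C)(C)C1)C2=C[C@H](O[Si](C)(C)C(C)(C)C)[C@H](C(=O)OCC[Si](C)(C)C)C2 | intermediate
34 | 2-(trimethylsilyl)ethyl (1S,2R,7R,7aR)-1-[(tert-butyldimethylsilyl)oxy]-7-formyl-4-[(1S)-1,3,3-trimethylcyclohexyl]-2,3,5,6,7,7a-hexahydro-1H-indene-2-carboxylate (endo adduct) | O=C[C@@H]1CCC([C@@]2(C)CCCC(C)(C)C2)=C3C[C@@H](C(=O)OCC[Si](C)(C)C)[C@@H](O[Si](C)(C)C(C)(C)C)[C@@H]31 | intermediate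
35 | (1S,2R,7S,7aR) epimer of 34, formyl equatorial (formed in the flask) | O=C[C@H]1CCC([C@@]2(C)CCCC(C)(C)C2)=C3C[C@@H](C(=O)OCC[Si](C)(C)C)[C@@H](O[Si](C)(C)C(C)(C)C)[C@@H]31 | intermediate
36 | 2-(trimethylsilyl)ethyl (1S,2R,7S,7aR)-1-[(tert-butyldimethylsilyl)oxy]-7-(hydroxymethyl)-4-[(1S)-1,3,3-trimethylcyclohexyl]-2,3,5,6,7,7a-hexahydro-1H-indene-2-carboxylate | OC[C@H]1CCC([C@@]2(C)CCCC(C)(C)C2)=C3C[C@@H](C(=O)OCC[Si](C)(C)C)[C@@H](O[Si](C)(C)C(C)(C)C)[C@@H]31 | intermediate
37 | butanoic anhydride | CCCC(=O)OC(=O)CCC | starting material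
38 | 2-(trimethylsilyl)ethyl (1S,2R,7S,7aR)-7-[(butanoyloxy)methyl]-1-[(tert-butyldimethylsilyl)oxy]-4-[(1S)-1,3,3-trimethylcyclohexyl]-2,3,5,6,7,7a-hexahydro-1H-indene-2-carboxylate | CCCC(=O)OC[C@H]1CCC([C@@]2(C)CCCC(C)(C)C2)=C3C[C@@H](C(=O)OCC[Si](C)(C)C)[C@@H](O[Si](C)(C)C(C)(C)C)[C@@H]31 | intermediate
39 | (1S,2R,7S,7aR)-7-[(butanoyloxy)methyl]-1-[(tert-butyldimethylsilyl)oxy]-4-[(1S)-1,3,3-trimethylcyclohexyl]-2,3,5,6,7,7a-hexahydro-1H-indene-2-carboxylic acid (as its carboxylate, formed in the flask) | CCCC(=O)OC[C@H]1CCC([C@@]2(C)CCCC(C)(C)C2)=C3C[C@@H](C(=O)O)[C@@H](O[Si](C)(C)C(C)(C)C)[C@@H]31 | intermediate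
40 | (1S,2R,7S,7aR)-7-[(butanoyloxy)methyl]-1-hydroxy-4-[(1S)-1,3,3-trimethylcyclohexyl]-2,3,5,6,7,7a-hexahydro-1H-indene-2-carboxylic acid | CCCC(=O)OC[C@H]1CCC([C@@]2(C)CCCC(C)(C)C2)=C3C[C@@H](C(=O)O)[C@@H](O)[C@@H]31 | intermediate
41 | mixed anhydride of 40 and benzenesulfonic acid (formed in the flask) | CCCC(=O)OC[C@H]1CCC([C@@]2(C)CCCC(C)(C)C2)=C3C[C@@H](C(=O)OS(=O)(=O)c4ccccc4)[C@@H](O)[C@@H]31 | intermediate
42 | target (1S,6R,7S,7aR,1'S by the locants above) | CCCC(=O)OC[C@H]1CCC([C@@]2(C)CCCC(C)(C)C2)=C2C[C@H]3C(=O)O[C@H]3[C@@H]21 | target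

**Step count**

Total: 19 steps. Longest linear sequence: 19 steps (1 and 2 to 42); all other inputs are commercial.

**Steps most likely to fail**

Step 14. Ring closure may stall because both unsaturated ends are encumbered (the alkyne by quaternary C1', the alkene by the silyloxy stereocentre), so that carbene transfer is slow and catalyst decay or intermolecular alkene metathesis takes over. The fallback avoids alkyne metathesis: C4a=C7a is made by ordinary diene metathesis and the C4 methylene by carbonyl olefination. It sets out from aldehyde 14 and comes back at diene 33. Commercial 4-bromopent-4-enoic acid (C=C(Br)CCC(=O)O) is taken through the operations of steps 10 to 13 to give bromo imide F1, syn aldol adduct F2, 2-(trimethylsilyl)ethyl ester F3 and silyl ether F4. Nozaki–Hiyama–Kishi coupling of F4 with 14 (CrCl2, NiCl2 cat., DMF) should give allylic alcohol F5 as carbinol epimers. Ring-closing diene metathesis with the same ruthenium catalyst should then give cyclopentenyl carbinol F6, Dess–Martin periodinane should give enone F7, and Wittig methylenation (Ph3P=CH2, toluene, 60 °C) should deliver 33.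

Step 15. Facial discrimination may be poor, or the twisted 2,3-disubstituted diene may react so slowly that the Lewis acid ionises the allylic silyl ether. The fallback closes ring D before ring B, so that a rigid cis-fused bicycle steers acrolein to its convex face. It sets out from diene 33 and comes back at target 42. Bu4NF should convert 33 into hydroxy acid F8, and PhSO2Cl in pyridine should close β-lactone diene F9. Thermal cycloaddition with acrolein (toluene, 80 °C) should give endo aldehyde F10, DBU should equilibrate it to equatorial aldehyde F11, NaBH4 at −78 °C should give alcohol F12, and butanoic anhydride 37 with pyridine should give 42.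

Step 12. The lithium alkoxide may cause retro-aldol cleavage of the aldolate or open the oxazolidinone ring instead of displacing it. The fallback uses an auxiliary that leaves under neutral alcoholysis. It sets out from acid 21 and comes back at hydroxy ester 30. Acid 21 is coupled (EDC, DMAP) with (R)-4-benzyl-1,3-thiazolidine-2-thione to give acyl thiazolidinethione F13. A titanium enolate aldol (TiCl4, i-Pr2NEt, N-methylpyrrolidinone, CH2Cl2, −78 °C) with acrolein 25 should give syn adduct F14 with the same configuration, and 2-(trimethylsilyl)ethanol 29 with imidazole should then displace the thione to give 30.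

**Further compounds**

F1 | step 14 | (R)-4-benzyl-3-(4-bromopent-4-enoyl)-1,3-oxazolidin-2-one | C=C(Br)CCC(=O)N1[C@H](Cc2ccccc2)COC1=O
F2 | step 14 | (R)-4-benzyl-3-[(2R,3S)-2-(2-bromoprop-2-en-1-yl)-3-hydroxypent-4-enoyl]-1,3-oxazolidin-2-one | C=C[C@H](O)[C@@H](CC(Br)=C)C(=O)N1[C@H](Cc2ccccc2)COC1=O
F3 | step 14 | 2-(trimethylsilyl)ethyl (2R,3S)-2-(2-bromoprop-2-en-1-yl)-3-hydroxypent-4-enoate | C=C[C@H](O)[C@@H](CC(Br)=C)C(=O)OCC[Si](C)(C)C
F4 | step 14 | 2-(trimethylsilyl)ethyl (2R,3S)-2-(2-bromoprop-2-en-1-yl)-3-[(tert-butyldimethylsilyl)oxy]pent-4-enoate | C=C[C@H](O[Si](C)(C)C(C)(C)C)[C@@H](CC(Br)=C)C(=O)OCC[Si](C)(C)C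
F5 | step 14 | 2-(trimethylsilyl)ethyl (2R,3S)-3-[(tert-butyldimethylsilyl)oxy]-2-(2-{hydroxy[(1S)-1,3,3-trimethylcyclohexyl]methyl}prop-2-en-1-yl)pent-4-enoate (carbinol epimers) | C=C[C@H](O[Si](C)(C)C(C)(C)C)[C@@H](CC(=C)C(O)[C@@]1(C)CCCC(C)(C)C1)C(=O)OCC[Si](C)(C)C
F6 | step 14 | 2-(trimethylsilyl)ethyl (1R,2S)-2-[(tert-butyldimethylsilyl)oxy]-4-{hydroxy[(1S)-1,3,3-trimethylcyclohexyl]methyl}cyclopent-3-ene-1-carboxylate (carbinol epimers) | OC([C@@]1(C)CCCC(C)(C)C1)C2=C[C@H](O[Si](C)(C)C(C)(C)C)[C@H](C(=O)OCC[Si](C)(C)C)C2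
F7 | step 14 | 2-(trimethylsilyl)ethyl (1R,2S)-2-[(tert-butyldimethylsilyl)oxy]-4-[(1S)-1,3,3-trimethylcyclohexane-1-carbonyl]cyclopent-3-ene-1-carboxylate | O=C([C@@]1(C)CCCC(C)(C)C1)C2=C[C@H](O[Si](C)(C)C(C)(C)C)[C@H](C(=O)OCC[Si](C)(C)C)C2
F8 | step 15 | (1R,2S)-2-hydroxy-4-{1-[(1S)-1,3,3-trimethylcyclohexyl]ethenyl}cyclopent-3-ene-1-carboxylic acid | C=C([C@@]1(C)CCCC(C)(C)C1)C2=C[C@H](O)[C@H](C(=O)O)C2
F9 | step 15 | (1R,5S)-3-{1-[(1S)-1,3,3-trimethylcyclohexyl]ethenyl}-6-oxabicyclo[3.2.0]hept-3-en-7-one | C=C([C@@]1(C)CCCC(C)(C)C1)C2=C[C@@H]3OC(=O)[C@@H]3C2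
F10 | step 15 | β-lactone aldehyde, endo adduct: 42 with formyl in place of the butanoyloxymethyl group and C1 inverted (C1–H cis to C7a–H) | O=C[C@@H]1CCC([C@@]2(C)CCCC(C)(C)C2)=C2C[C@H]3C(=O)O[C@H]3[C@@H]21
F11 | step 15 | β-lactone aldehyde, equatorial epimer: 42 with formyl in place of the butanoyloxymethyl group (C1–H trans to C7a–H) | O=C[C@H]1CCC([C@@]2(C)CCCC(C)(C)C2)=C2C[C@H]3C(=O)O[C@H]3[C@@H]21
F12 | step 15 | β-lactone alcohol: 42 lacking the butanoyl group | OC[C@H]1CCC([C@@]2(C)CCCC(C)(C)C2)=C2C[C@H]3C(=O)O[C@H]3[C@@H]21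
F13 | step 12 | (R)-4-benzyl-3-{5-[(1S)-1,3,3-trimethylcyclohexyl]pent-4-ynoyl}-1,3-thiazolidine-2-thione | O=C(CCC#C[C@@]1(C)CCCC(C)(C)C1)N2[C@H](Cc3ccccc3)CSC2=S
F14 | step 12 | (R)-4-benzyl-3-[(2R,3S)-3-hydroxy-2-{3-[(1S)-1,3,3-trimethylcyclohexyl]prop-2-yn-1-yl}pent-4-enoyl]-1,3-thiazolidine-2-thione | C=C[C@H](O)[C@@H](CC#C[C@@]1(C)CCCC(C)(C)C1)C(=O)N2[C@H](Cc3ccccc3)CSC2=S
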